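A direct plan would condense 4,6-dihydroxy-1-benzofuran-3(2H)-one A1 with the diphenylmethylene ketal of protocatechualdehyde A2 to aurone A3, acetylate it and add bromine to give dibromide A4, enlarge the furanone with alkali (Auwers reaction) to quercetin ring B ketal A5, then benzylate at O3 and O7 to dibenzyl ether A6, cleave the ketal, sulfate and hydrogenolyse. Its weakest steps would be:
(a) the bromine addition, which would expose an electron-rich benzodioxole and an acid-labile ketal to Br2 and HBr and pass on a crude diastereomer mixture;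
(b) the alkali ring enlargement, in which closure of ring C would have to outrun dehydrobromination, reversion to the aurone and benzilic acid rearrangement, so the ring closure is left to chance;
(c) the late sorting of hydroxyl groups, in which three protecting-group steps add no skeletal bond and the 3,7-selective benzylation of a triol, resting only on the chelated 5-OH, would be run on late material.

Plan of the new route: the retrosynthesis cuts the two S–O bonds, then ring A at C4a–C5, C5–C6 and C7–C8, then the C2–C1' bond.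
Ring C is bought as kojic acid, ring B is attached to it by Suzuki coupling, and ring A is built last from open-chain pieces.
Enabling feature: ring A has oxygens on C5 and C7 in a 1,3-relation, CH at C6 and C8, and shares C4a=C8a with a 4-pyranone that has a free C4a–H; this is the product pattern of a Danheiser benzannulation of a pyranonylketene (C5, C8) with an alkoxyacetylene (C6, C7–O).
No aurone, bromine addition or ring enlargement occurs, and each oxygen enters already differentiated (3-O as 4-methoxybenzyl ether, 7-O as benzyl ether from the alkyne, 5-OH free from the ketene carbon), so no polyol is protected selectively.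
The target has no stereocentre.

Key step: step 9

Assumption: the target is drawn as the free bis(hydrogen sulfate); because free aryl hydrogen sulfates hydrolyse autocatalytically, the two sulfated compounds of the route would be handled as disodium salts and the acid form of the target released only by brief contact with a cold proton-form resin. TBS = tert-butyldimethylsilyl, PMB = 4-methoxybenzyl.

**Step 1**
Reactants: 1 4-bromobenzene-1,2-diol
Product: 2 4-bromo-1,2-bis(tert-butyldimethylsilyloxy)benzene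
Conditions: TBSCl (2.3 equiv), imidazole, DMF, rt
Reagents that add atoms: tert-butyldimethylsilyl chloride, CC(C)(C)[Si](C)(C)Cl
Why: Imidazole-promoted O-silylation of both phenols gives silyl ethers that stand organolithium, palladium coupling and ketene chemistry and can later be removed by fluoride without touching benzylic ethers.

**Step 2**
Reactants: 2 4-bromo-1,2-bis(tert-butyldimethylsilyloxy)benzene
Product: 3 2-[3,4-bis(tert-butyldimethylsilyloxy)phenyl]-4,4,5,5-tetramethyl-1,3,2-dioxaborolane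
Conditions: n-BuLi, THF, −78 °C; then iPrOBpin, −78 °C to rt; aq. NH4Cl
Reagents that add atoms: 2-isopropoxy-4,4,5,5-tetramethyl-1,3,2-dioxaborolane, CC(C)OB1OC(C)(C)C(C)(C)O1
Why: Bromine–lithium exchange followed by borylation of the aryllithium should be clean because lithium sits meta and para to the silyloxy groups, so no ortho O-to-C silyl shift can occur.

**Step 3**
Reactants: 4 benzyl alcohol; 5 trichloroethylene
Product: 7 benzyl ethynyl ether, via benzyl (E)-1,2-dichlorovinyl ether 6 (not isolated)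
Conditions: KH, THF, 0 °C; Cl2C=CHCl, −50 °C to rt; then n-BuLi (2.4 equiv), −78 °C; MeOH, −78 °C; kept below 0 °C and used at once
Reagents that add atoms: none
Why: In this one-pot ynol ether synthesis the alkoxide adds to dichloroacetylene formed in situ, and n-BuLi then effects elimination and chlorine–lithium exchange to the lithium alkoxyacetylide, which is protonated; the ether is kept cold because benzyl alkynyl ethers undergo [3,3] rearrangement near 60 °C.

**Step 4**
Reactants: 8 kojic acid [5-hydroxy-2-(hydroxymethyl)-4H-pyran-4-one]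
Product: 9 2-bromo-3-hydroxy-6-(hydroxymethyl)-4H-pyran-4-one
Conditions: NBS (1.05 equiv), MeCN, 0 °C to rt
Reagents that add atoms: N-bromosuccinimide, O=C1CCC(=O)N1Br
Why: Electrophilic bromination should take place at the enol carbon next to the ring oxygen and ortho to the hydroxyl, the same site at which kojic acid undergoes Mannich and aldol reactions.

**Step 5**
Reactants: 9 2-bromo-3-hydroxy-6-(hydroxymethyl)-4H-pyran-4-one
Product: 10 2-bromo-6-(hydroxymethyl)-3-[(4-methoxybenzyl)oxy]-4H-pyran-4-one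
Conditions: PMBCl (1.1 equiv), K2CO3, DMF, 50 °C
Reagents that add atoms: 4-methoxybenzyl chloride, COc1ccc(CCl)cc1
Why: Williamson etherification should select the acidic enolic hydroxyl over the primary alcohol, which K2CO3 does not ionise, and the PMB ether later leaves in the same hydrogenolysis as the 7-benzyl ether.

**Step 6**
Reactants: 10 2-bromo-6-(hydroxymethyl)-3-[(4-methoxybenzyl)oxy]-4H-pyran-4-one; 3 2-[3,4-bis(tert-butyldimethylsilyloxy)phenyl]-4,4,5,5-tetramethyl-1,3,2-dioxaborolane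
Product: 11 2-[3,4-bis(tert-butyldimethylsilyloxy)phenyl]-6-(hydroxymethyl)-3-[(4-methoxybenzyl)oxy]-4H-pyran-4-one
Conditions: PdCl2(dppf) (5 mol %), K3PO4, 1,4-dioxane/H2O (10:1), 70 °C, Ar
Reagents that add atoms: none
Why: Suzuki–Miyaura coupling forms the C2–C1' bond because the 2-bromo-4-pyranone is a vinylogous acyl bromide that adds readily to zerovalent palladium, while the free primary alcohol and the silyl ethers tolerate the mild phosphate base.

**Step 7**
Reactants: 11 2-[3,4-bis(tert-butyldimethylsilyloxy)phenyl]-6-(hydroxymethyl)-3-[(4-methoxybenzyl)oxy]-4H-pyran-4-one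
Product: 13 6-[3,4-bis(tert-butyldimethylsilyloxy)phenyl]-5-[(4-methoxybenzyl)oxy]-4-oxo-4H-pyran-2-carboxylic acid, via pyranone-2-carbaldehyde 12 (not isolated)
Conditions: TEMPO (0.2 equiv), PhI(OAc)2 (2.5 equiv), MeCN/H2O (1:1), rt
Reagents that add atoms: water, O
Why: Oxoammonium oxidation takes the primary alcohol to the electron-poor aldehyde 12, whose hydrate is oxidised on to the acid, and PMB ether, aryl silyl ethers and pyranone are inert to this oxidant.

**Step 8**
Reactants: 13 6-[3,4-bis(tert-butyldimethylsilyloxy)phenyl]-5-[(4-methoxybenzyl)oxy]-4-oxo-4H-pyran-2-carboxylic acid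
Product: 15 2-[3,4-bis(tert-butyldimethylsilyloxy)phenyl]-6-(2-diazoacetyl)-3-[(4-methoxybenzyl)oxy]-4H-pyran-4-one, via isobutyl carbonic mixed anhydride 14 (not isolated)
Conditions: iBuOCOCl, N-methylmorpholine, THF, −15 °C; then Me3SiCHN2 (2.5 equiv), MeCN, 0 °C to rt; aq. NaHCO3
Reagents that add atoms: trimethylsilyldiazomethane, C[Si](C)(C)C=[N+]=[N-]
Why: In this Arndt–Eistert-type diazoketone synthesis the diazo carbon is acylated at the more electrophilic pyranoyl carbonyl of the mixed anhydride with loss of the silyl group, and no HCl is formed that could endanger the PMB and silyl ethers.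

**Step 9**
Reactants: 15 2-[3,4-bis(tert-butyldimethylsilyloxy)phenyl]-6-(2-diazoacetyl)-3-[(4-methoxybenzyl)oxy]-4H-pyran-4-one; 7 benzyl ethynyl ether
Product: 20 7-(benzyloxy)-2-[3,4-bis(tert-butyldimethylsilyloxy)phenyl]-5-hydroxy-3-[(4-methoxybenzyl)oxy]-4H-chromen-4-one, via pyranonylketene 16 (not isolated), via 3-benzyloxy-4-pyranonylcyclobutenone 17 (not isolated), via dienylketene 18 (not isolated), via 4aH-chromene-4,5-dione tautomer 19 (not isolated)
Conditions: 7 (3 equiv), degassed CH2Cl2 (0.03 M), LEDs (440–450 nm), 15 °C; excess 7 evaporated below 25 °C; then toluene, 80 °C, dark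
Reagents that add atoms: none
Why: Blue light excites the n–π* band of diazoketone 15, which loses N2 with 1,2-shift of the pyranonyl group (Wolff rearrangement) to ketene 16; the nucleophilic CH terminus of ynol ether 7 adds to the ketene carbonyl carbon in a regiospecific [2+2] cycloaddition to cyclobutenone 17, which on warming opens by reversible 4π electrocyclic cleavage to dienylketene 18. The closest known reaction type is the Danheiser benzannulation in its photochemical Wolff variant, established for alkenyl and heteroaryl diazomethyl ketones with alkoxy- and silyloxyacetylenes. Ring A is closed by 6π electrocyclisation of 18 (C5–C4a bond, in polar terms attack of the nucleophilic α-carbon of the vinylogous ester O1–C8a=C4a on the ketene) after C5–C6 and C7–C8 were joined in the [2+2] step, and dienone 19 tautomerises to the phenol, held by the hydrogen bond from 5-OH to the C4 carbonyl. No stereocentre survives, since C8 of 17 and C4a of 19 are transient. The step needs the 5-hydroxy-7-alkoxy pattern, closure at one site and no photoreaction of the 3-alkoxy-2-arylpyranone (γ-hydrogen abstraction from its OCH2 group); these are secured by the polarity of the ynol ether, by C4a being the only carbon neighbour of C8a in ring C, and by irradiating at 450 nm, where only the diazoketone should absorb, with the thermal finish in the dark. Excess 7 is removed before heating because it would rearrange to a ketene near 60 °C and acylate the product.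

**Step 10**
Reactants: 20 7-(benzyloxy)-2-[3,4-bis(tert-butyldimethylsilyloxy)phenyl]-5-hydroxy-3-[(4-methoxybenzyl)oxy]-4H-chromen-4-one
Product: 21 7-(benzyloxy)-2-(3,4-dihydroxyphenyl)-5-hydroxy-3-[(4-methoxybenzyl)oxy]-4H-chromen-4-one
Conditions: Bu4NF (2.2 equiv), AcOH (2.5 equiv), THF, 0 °C, Ar
Reagents that add atoms: none
Why: Fluoride cleaves only the two aryl silyl ethers, the acetic acid buffer keeps the liberated catechol from air oxidation as its phenoxide, and benzyl and PMB ethers are untouched, so exactly the two ring B hydroxyls are set free.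

**Step 11**
Reactants: 21 7-(benzyloxy)-2-(3,4-dihydroxyphenyl)-5-hydroxy-3-[(4-methoxybenzyl)oxy]-4H-chromen-4-one
Product: 22 4-{7-(benzyloxy)-5-hydroxy-3-[(4-methoxybenzyl)oxy]-4-oxo-4H-chromen-2-yl}-1,2-phenylene bis(hydrogen sulfate)
Conditions: SO3·NMe3 (10 equiv), Et3N, DMF, 55 °C; then sulfonic acid resin (sodium form), C18 silica
Reagents that add atoms: sulfur trioxide trimethylamine complex, C[N+](C)(C)S(=O)(=O)[O-]
Why: O-sulfonation of phenols by an amine–SO3 complex should take place at the two ring B hydroxyls, the only free ones apart from the chelated and far less nucleophilic 5-OH, and excess reagent with gentle warming should drive the slower second sulfation.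

**Step 12**
Reactants: 22 4-{7-(benzyloxy)-5-hydroxy-3-[(4-methoxybenzyl)oxy]-4-oxo-4H-chromen-2-yl}-1,2-phenylene bis(hydrogen sulfate)
Product: 23 4-(3,5,7-trihydroxy-4-oxo-4H-chromen-2-yl)-1,2-phenylene bis(hydrogen sulfate)
Conditions: H2 (1 atm), Pd/C (10% Pd on carbon), MeOH/H2O, rt (disodium salt); filtration, freeze-drying; acid form by sulfonic acid resin (proton form), 0 °C
Reagents that add atoms: none
Why: Heterogeneous hydrogenolysis should cleave the benzyl and the PMB ether, while aryl sulfate anions, the chromone C2=C3 bond and the aromatic rings are not reduced at 1 atm and room temperature.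

**Compound list**

1 | 4-bromobenzene-1,2-diol | Oc1ccc(Br)cc1O | starting material
2 | 4-bromo-1,2-bis(tert-butyldimethylsilyloxy)benzene | CC(C)(C)[Si](C)(C)Oc1ccc(Br)cc1O[Si](C)(C)C(C)(C)C | intermediate
3 | 2-[3,4-bis(tert-butyldimethylsilyloxy)phenyl]-4,4,5,5-tetramethyl-1,3,2-dioxaborolane | CC(C)(C)[Si](C)(C)Oc1ccc(B2OC(C)(C)C(C)(C)O2)cc1O[Si](C)(C)C(C)(C)C | intermediate
4 | benzyl alcohol | OCc1ccccc1 | starting material
5 | trichloroethylene | ClC=C(Cl)Cl | starting material
6 | benzyl (E)-1,2-dichlorovinyl ether (not isolated) | Cl/C=C(/Cl)OCc1ccccc1 | intermediate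
7 | benzyl ethynyl ether | C#COCc1ccccc1 | intermediate
8 | kojic acid, 5-hydroxy-2-(hydroxymethyl)-4H-pyran-4-one | OCc1cc(=O)c(O)co1 | starting material
9 | 2-bromo-3-hydroxy-6-(hydroxymethyl)-4H-pyran-4-one | OCc1cc(=O)c(O)c(Br)o1 | intermediate
10 | 2-bromo-6-(hydroxymethyl)-3-[(4-methoxybenzyl)oxy]-4H-pyran-4-one | COc1ccc(COc2c(Br)oc(CO)cc2=O)cc1 | intermediate
11 | 2-[3,4-bis(tert-butyldimethylsilyloxy)phenyl]-6-(hydroxymethyl)-3-[(4-methoxybenzyl)oxy]-4H-pyran-4-one | COc1ccc(COc2c(-c3ccc(O[Si](C)(C)C(C)(C)C)c(O[Si](C)(C)C(C)(C)C)c3)oc(CO)cc2=O)cc1 | intermediate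
12 | 6-[3,4-bis(tert-butyldimethylsilyloxy)phenyl]-5-[(4-methoxybenzyl)oxy]-4-oxo-4H-pyran-2-carbaldehyde (not isolated) | COc1ccc(COc2c(-c3ccc(O[Si](C)(C)C(C)(C)C)c(O[Si](C)(C)C(C)(C)C)c3)oc(C=O)cc2=O)cc1 | intermediate
13 | 6-[3,4-bis(tert-butyldimethylsilyloxy)phenyl]-5-[(4-methoxybenzyl)oxy]-4-oxo-4H-pyran-2-carboxylic acid | COc1ccc(COc2c(-c3ccc(O[Si](C)(C)C(C)(C)C)c(O[Si](C)(C)C(C)(C)C)c3)oc(C(=O)O)cc2=O)cc1 | intermediate
14 | isobutyl carbonic anhydride of acid 13 (not isolated) | COc1ccc(COc2c(-c3ccc(O[Si](C)(C)C(C)(C)C)c(O[Si](C)(C)C(C)(C)C)c3)oc(C(=O)OC(=O)OCC(C)C)cc2=O)cc1 | intermediate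
15 | 2-[3,4-bis(tert-butyldimethylsilyloxy)phenyl]-6-(2-diazoacetyl)-3-[(4-methoxybenzyl)oxy]-4H-pyran-4-one | COc1ccc(COc2c(-c3ccc(O[Si](C)(C)C(C)(C)C)c(O[Si](C)(C)C(C)(C)C)c3)oc(C(=O)C=[N+]=[N-])cc2=O)cc1 | intermediate
16 | 2-[3,4-bis(tert-butyldimethylsilyloxy)phenyl]-3-[(4-methoxybenzyl)oxy]-6-(2-oxoethenyl)-4H-pyran-4-one (pyranonylketene, not isolated) | COc1ccc(COc2c(-c3ccc(O[Si](C)(C)C(C)(C)C)c(O[Si](C)(C)C(C)(C)C)c3)oc(C=C=O)cc2=O)cc1 | intermediate
17 | 6-[2-(benzyloxy)-4-oxocyclobut-2-en-1-yl]-2-[3,4-bis(tert-butyldimethylsilyloxy)phenyl]-3-[(4-methoxybenzyl)oxy]-4H-pyran-4-one (racemic, not isolated) | COc1ccc(COc2c(-c3ccc(O[Si](C)(C)C(C)(C)C)c(O[Si](C)(C)C(C)(C)C)c3)oc(C4C(=O)C=C4OCc4ccccc4)cc2=O)cc1 | intermediate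
18 | 6-[(1E)-2-(benzyloxy)-4-oxobuta-1,3-dien-1-yl]-2-[3,4-bis(tert-butyldimethylsilyloxy)phenyl]-3-[(4-methoxybenzyl)oxy]-4H-pyran-4-one (dienylketene, pyranonyl and ketene groups cis, not isolated) | COc1ccc(COc2c(-c3ccc(O[Si](C)(C)C(C)(C)C)c(O[Si](C)(C)C(C)(C)C)c3)oc(/C=C(\C=C=O)OCc3ccccc3)cc2=O)cc1 | intermediate
19 | 7-(benzyloxy)-2-[3,4-bis(tert-butyldimethylsilyloxy)phenyl]-3-[(4-methoxybenzyl)oxy]-4aH-chromene-4,5-dione (racemic, not isolated) | COc1ccc(COC2=C(c3ccc(O[Si](C)(C)C(C)(C)C)c(O[Si](C)(C)C(C)(C)C)c3)OC3=CC(OCc4ccccc4)=CC(=O)C3C2=O)cc1 | intermediate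
20 | 7-(benzyloxy)-2-[3,4-bis(tert-butyldimethylsilyloxy)phenyl]-5-hydroxy-3-[(4-methoxybenzyl)oxy]-4H-chromen-4-one | O=c1c(OCc2ccc(OC)cc2)c(-c2ccc(O[Si](C)(C)C(C)(C)C)c(O[Si](C)(C)C(C)(C)C)c2)oc2cc(OCc3ccccc3)cc(O)c12 | intermediate
21 | 7-(benzyloxy)-2-(3,4-dihydroxyphenyl)-5-hydroxy-3-[(4-methoxybenzyl)oxy]-4H-chromen-4-one | O=c1c(OCc2ccc(OC)cc2)c(-c2ccc(O)c(O)c2)oc2cc(OCc3ccccc3)cc(O)c12 | intermediate
22 | 4-{7-(benzyloxy)-5-hydroxy-3-[(4-methoxybenzyl)oxy]-4-oxo-4H-chromen-2-yl}-1,2-phenylene bis(hydrogen sulfate) | O=c1c(OCc2ccc(OC)cc2)c(-c2ccc(OS(=O)(=O)O)c(OS(=O)(=O)O)c2)oc2cc(OCc3ccccc3)cc(O)c12 | intermediate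
23 | 4-(3,5,7-trihydroxy-4-oxo-4H-chromen-2-yl)-1,2-phenylene bis(hydrogen sulfate) | O=c1c(O)c(-c2ccc(OS(=O)(=O)O)c(OS(=O)(=O)O)c2)oc2cc(O)cc(O)c12 | target

Total step count: 12. Longest linear sequence: 9 steps (steps 4 to 12, from kojic acid).

**Steps most likely to fail**

Step 9 (benzannulation). The ketene may dimerise or be captured by adventitious nucleophiles before it meets the alkyne, the pyranone chromophore may undergo its own photoreaction, or the alkynyl ether may rearrange. Fallback without light, setting out from diazoketone 15: a silver-catalysed Wolff rearrangement in the dark (PhCO2Ag, Et3N, THF/H2O) would give {6-[3,4-bis(tert-butyldimethylsilyloxy)phenyl]-5-[(4-methoxybenzyl)oxy]-4-oxo-4H-pyran-2-yl}acetic acid F1. 1-Chloro-N,N,2-trimethylprop-1-en-1-amine in CH2Cl2 would convert it under neutral conditions into {6-[3,4-bis(tert-butyldimethylsilyloxy)phenyl]-5-[(4-methoxybenzyl)oxy]-4-oxo-4H-pyran-2-yl}acetyl chloride F2. Slow addition of F2 to Et3N and alkyne 7 would generate ketene 16 by dehydrochlorination, which would pass through 17 and, after heating in toluene, come back to the route at 20.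

Step 11 (double sulfation). The second sulfation may stall next to the first anionic sulfate, or forcing conditions may begin to sulfate the chelated 5-OH. Fallback through neutral sulfate diesters, setting out from catechol 21: 2,2,2-trichloroethyl chlorosulfate (Et3N, DMAP, THF, 0 °C to rt) would give 4-{7-(benzyloxy)-5-hydroxy-3-[(4-methoxybenzyl)oxy]-4-oxo-4H-chromen-2-yl}-1,2-phenylene bis(2,2,2-trichloroethyl) bis(sulfate) F3 without charge build-up. Pd/C with HCO2NH4 in MeOH would then remove both trichloroethyl groups and both benzylic ethers in one operation and come back to the route at 23 (as its ammonium salt).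

Step 8 (diazoketone formation). Acylation of the weakly nucleophilic silyldiazomethane may be slow, or attack may occur at the carbonate carbonyl and return the acid. Fallback by diazo transfer, setting out from alcohol 11: MnO2 in CH2Cl2 would stop at aldehyde 12, and MeMgBr (THF, −78 °C) would give 2-[3,4-bis(tert-butyldimethylsilyloxy)phenyl]-6-(1-hydroxyethyl)-3-[(4-methoxybenzyl)oxy]-4H-pyran-4-one F4. Dess–Martin periodinane would give 6-acetyl-2-[3,4-bis(tert-butyldimethylsilyloxy)phenyl]-3-[(4-methoxybenzyl)oxy]-4H-pyran-4-one F5. LiN(SiMe3)2 and CF3CO2CH2CF3 (THF, −78 °C) would give the trifluoroacetylated diketone 1-{6-[3,4-bis(tert-butyldimethylsilyloxy)phenyl]-5-[(4-methoxybenzyl)oxy]-4-oxo-4H-pyran-2-yl}-4,4,4-trifluorobutane-1,3-dione F6 (not isolated). MsN3 and Et3N in wet MeCN would then transfer the diazo group with loss of the trifluoroacetyl group and come back to the route at 15.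

**Further compounds**

F1 | step 9 | {6-[3,4-bis(tert-butyldimethylsilyloxy)phenyl]-5-[(4-methoxybenzyl)oxy]-4-oxo-4H-pyran-2-yl}acetic acid | COc1ccc(COc2c(-c3ccc(O[Si](C)(C)C(C)(C)C)c(O[Si](C)(C)C(C)(C)C)c3)oc(CC(=O)O)cc2=O)cc1
F2 | step 9 | {6-[3,4-bis(tert-butyldimethylsilyloxy)phenyl]-5-[(4-methoxybenzyl)oxy]-4-oxo-4H-pyran-2-yl}acetyl chloride | COc1ccc(COc2c(-c3ccc(O[Si](C)(C)C(C)(C)C)c(O[Si](C)(C)C(C)(C)C)c3)oc(CC(=O)Cl)cc2=O)cc1
F3 | step 11 | 4-{7-(benzyloxy)-5-hydroxy-3-[(4-methoxybenzyl)oxy]-4-oxo-4H-chromen-2-yl}-1,2-phenylene bis(2,2,2-trichloroethyl) bis(sulfate) | O=c1c(OCc2ccc(OC)cc2)c(-c2ccc(OS(=O)(=O)OCC(Cl)(Cl)Cl)c(OS(=O)(=O)OCC(Cl)(Cl)Cl)c2)oc2cc(OCc3ccccc3)cc(O)c12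
F4 | step 8 | 2-[3,4-bis(tert-butyldimethylsilyloxy)phenyl]-6-(1-hydroxyethyl)-3-[(4-methoxybenzyl)oxy]-4H-pyran-4-one (racemic) | COc1ccc(COc2c(-c3ccc(O[Si](C)(C)C(C)(C)C)c(O[Si](C)(C)C(C)(C)C)c3)oc(C(C)O)cc2=O)cc1
F5 | step 8 | 6-acetyl-2-[3,4-bis(tert-butyldimethylsilyloxy)phenyl]-3-[(4-methoxybenzyl)oxy]-4H-pyran-4-one | COc1ccc(COc2c(-c3ccc(O[Si](C)(C)C(C)(C)C)c(O[Si](C)(C)C(C)(C)C)c3)oc(C(C)=O)cc2=O)cc1
F6 | step 8 | 1-{6-[3,4-bis(tert-butyldimethylsilyloxy)phenyl]-5-[(4-methoxybenzyl)oxy]-4-oxo-4H-pyran-2-yl}-4,4,4-trifluorobutane-1,3-dione | COc1ccc(COc2c(-c3ccc(O[Si](C)(C)C(C)(C)C)c(O[Si](C)(C)C(C)(C)C)c3)oc(C(=O)CC(=O)C(F)(F)F)cc2=O)cc1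
A1 | direct plan | 4,6-dihydroxy-1-benzofuran-3(2H)-one | O=C1COc2cc(O)cc(O)c12
A2 | direct plan | 2,2-diphenyl-1,3-benzodioxole-5-carbaldehyde | O=Cc1ccc2OC(c3ccccc3)(c3ccccc3)Oc2c1
A3 | direct plan | (2Z)-2-[(2,2-diphenyl-1,3-benzodioxol-5-yl)methylidene]-4,6-dihydroxy-1-benzofuran-3(2H)-one | O=C1c2c(O)cc(O)cc2O/C1=C\c1ccc2OC(c3ccccc3)(c3ccccc3)Oc2c1
A4 | direct plan | 2-bromo-2-[bromo(2,2-diphenyl-1,3-benzodioxol-5-yl)methyl]-3-oxo-2,3-dihydro-1-benzofuran-4,6-diyl diacetate (diastereomer mixture) | CC(=O)Oc1cc(OC(C)=O)c2C(=O)C(Br)(C(Br)c3ccc4OC(c5ccccc5)(c5ccccc5)Oc4c3)Oc2c1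
A5 | direct plan | 2-(2,2-diphenyl-1,3-benzodioxol-5-yl)-3,5,7-trihydroxy-4H-chromen-4-one | O=c1c(O)c(-c2ccc3OC(c4ccccc4)(c4ccccc4)Oc3c2)oc2cc(O)cc(O)c12
A6 | direct plan | 3,7-bis(benzyloxy)-2-(2,2-diphenyl-1,3-benzodioxol-5-yl)-5-hydroxy-4H-chromen-4-one | O=c1c(OCc2ccccc2)c(-c2ccc3OC(c4ccccc4)(c4ccccc4)Oc3c2)oc2cc(OCc3ccccc3)cc(O)c12
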